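**Assumption:** the SMILES encodes the (S)-α-hydroxy ketone (CIP S). It is therefore built from L-tyrosine-derived (S)-4-hydroxyphenyllactic acid, and no ring is constructed in the route.

## Retrosynthetic overview
1. Lespeflorin C6 ⇒ bis-MOM-protected 3,5-diprenyl-2,4-dihydroxyphenyl ketone, by final MOM removal.
2. Diprenyl ketone ⇒ 2,4-dihydroxyphenyl ketone, by double ketone-directed C3/C5 C-prenylation.
3. 2,4-Dihydroxyphenyl ketone ⇒ resorcinol mono-ester of the protected (S)-hydroxy acid, by a photo-Fries rearrangement. This is the key C(aryl)–C(=O) bond-forming step.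
4. The ester comes from resorcinol and (S)-4-hydroxyphenyllactic acid, a chiral-pool acid that supplies the only stereocenter.

## Route

**Step 1**
Reactants: 1 (S)-2-hydroxy-3-(4-hydroxyphenyl)propanoic acid; 2 chloromethyl methyl ether (MOMCl)
Product: 3 (S)-2-(methoxymethoxy)-3-[4-(methoxymethoxy)phenyl]propanoic acid
Conditions: (i) MOMCl (4 equiv), i-Pr2NEt (5 equiv), CH2Cl2, 0 °C→rt, 12 h; (ii) LiOH (5 equiv), THF/H2O 3:1, rt, 2 h; acidify to pH 3 (one pot, telescoped)
Reagents that add atoms: MOMCl, ClCOC
Why: Alkylation of the phenol, the secondary alcohol and the carboxylate gives the tris-MOM compound, and mild saponification cleaves only the MOM ester. Both stereo-relevant C–H and C–O bonds are untouched, so the (S) center from the chiral-pool acid is retained.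

**Step 2**
Reactants: 3 protected acid; 4 resorcinol (benzene-1,3-diol, 3 equiv)
Product: 5 3-hydroxyphenyl (S)-2-(methoxymethoxy)-3-[4-(methoxymethoxy)phenyl]propanoate
Conditions: EDC·HCl (1.2 equiv), DMAP (0.2 equiv), CH2Cl2, 0 °C, 4 h
Reagents that add atoms: none
Why: Steglich-type esterification. Excess resorcinol favors the mono-ester, and the mild low-temperature carbodiimide conditions do not epimerize the α-alkoxy acid.

**Step 3**
Reactants: 5 resorcinol mono-ester
Product: 6 (S)-1-(2,4-dihydroxyphenyl)-2-(methoxymethoxy)-3-[4-(methoxymethoxy)phenyl]propan-1-one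
Conditions: hν (254 nm, Rayonet, quartz), MeCN (0.01 M), N2, 10 °C, 1–2 h
Reagents that add atoms: none
Why: Proposed new method: photo-Fries rearrangement of an aryl ester of an α-alkoxy (chiral) acid on a resorcinol mono-ester. Homolysis of the ArO–C(=O) bond gives an aryloxyl/α-alkoxyacyl radical pair that recombines in the solvent cage at C4/C6 of the resorcinol ring. Both positions are equivalent and give the same 2,4-dihydroxyphenyl ketone, which is stabilized by the H-bonded 2-OH and absorbs light as an inner filter. The α-carbon is not a radical center, so cage recombination is stereoretentive. The closest known reaction is the Anderson–Reese photo-Fries of aryl acetates and benzoates.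

**Step 4**
Reactants: 6 ketone; 7 prenyl bromide (1-bromo-3-methylbut-2-ene, 3 equiv)
Product: 8 (S)-1-(2,4-dihydroxy-3,5-bis(3-methylbut-2-enyl)phenyl)-2-(methoxymethoxy)-3-[4-(methoxymethoxy)phenyl]propan-1-one
Conditions: KOH (3.5 equiv), MeOH/H2O 4:1, 0 °C→rt, 12 h, dark
Reagents that add atoms: prenyl bromide, CC(C)=CCBr
Why: Phenoxide C-alkylation (SN2) in protic solvent is favored by H-bonding of the phenoxide oxygen. It goes at the two activated positions ortho to the 4-O⁻, C3 and C5, since C6 is meta to both oxygens. The 4-phenoxide para to the C=O makes the ketone non-enolizable, so the α-stereocenter is not epimerized. The MOM ethers are base-stable.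

**Step 5**
Reactants: 8 bis-MOM diprenyl ketone
Product: 9 Lespeflorin C6
Conditions: ZnBr2 (6 equiv), n-PrSH (10 equiv), CH2Cl2, 0 °C→rt, 1 h
Reagents that add atoms: none (the MOM groups leave as MOM-SPr)
Why: Lewis acid/thiol cleavage of MOM ethers is mild and leaves the trisubstituted alkenes and the α-hydroxy ketone intact. There is no base or strong Brønsted acid, so neither chroman cyclization nor α-epimerization is expected.

## Checks performed
- **Target match:** the product has a 2,4-dihydroxy-3,5-diprenylphenyl ketone, a CH(OH) at C2, a CH2 and a 4-hydroxyphenyl group. The acyl group is ortho to one OH and para to the other, and the ring H is at C6. The configuration is S, the same as L-tyrosine-derived acid 1.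
- **Atom balance:** the carbon skeleton of 1 plus the resorcinol C6 ring plus two C5 prenyl units equals the target C30 skeleton. Only protecting groups and the leaving groups of the coupling reagents are lost.
- **Group compatibility:** the MOM ethers survive EDC, 254 nm light and KOH. The prenyl alkenes are added after irradiation and are never exposed to strong acid.
- **Stereocenter:** it is set by the chiral-pool acid and is never touched by a reaction at the carbinol carbon.

## Compound list
1 | (S)-2-hydroxy-3-(4-hydroxyphenyl)propanoic acid | O=C(O)[C@@H](O)Cc1ccc(O)cc1 | starting material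
2 | chloromethyl methyl ether | ClCOC | starting material
3 | (S)-2-(MOMO)-3-[4-(MOMO)phenyl]propanoic acid | O=C(O)[C@@H](OCOC)Cc1ccc(OCOC)cc1 | intermediate
4 | resorcinol | Oc1cccc(O)c1 | starting material
5 | 3-hydroxyphenyl (S)-2-(MOMO)-3-[4-(MOMO)phenyl]propanoate | O=C(Oc1cccc(O)c1)[C@@H](OCOC)Cc1ccc(OCOC)cc1 | intermediate
6 | (S)-1-(2,4-dihydroxyphenyl)-2-(MOMO)-3-[4-(MOMO)phenyl]propan-1-one | O=C(c1ccc(O)cc1O)[C@@H](OCOC)Cc1ccc(OCOC)cc1 | intermediate
7 | prenyl bromide | CC(C)=CCBr | starting material
8 | bis-MOM diprenyl ketone | O=C(c1cc(CC=C(C)C)c(O)c(CC=C(C)C)c1O)[C@@H](OCOC)Cc1ccc(OCOC)cc1 | intermediate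
9 | Lespeflorin C6 | CC(C)=CCc1cc(C(=O)[C@@H](O)Cc2ccc(O)cc2)c(O)c(CC=C(C)C)c1O | target

**Total steps:** 5. **Longest linear sequence:** 5 steps.

## Three steps most likely to fail
1. **Step 3 (proposed new photo-Fries).** α-Alkoxyacyl radicals lose CO quickly, which would give decarbonylated ethers or alkylphenols, and 254 nm light may also damage the prenyl-free but electron-rich rings.
   - *Fallback (known chemistry, different approach):* drop the photochemistry and run a Lewis-acid Fries/Nencki-type acylation of resorcinol with the acid chloride of 3 (or BF3·OEt2 on ester 5), re-MOM-protecting if MOM groups are lost.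
2. **Step 4 (double C-prenylation).** Yield and mono/di selectivity are modest, and O-prenylation, prenyl-methyl ether formation and dearomatized by-products compete.
   - *Fallback (different approach):* di-iodinate 6 at C3/C5 with NIS, then Pd-catalyzed Stille coupling with prenyl-SnBu3 to install both prenyls, checking for branched-isomer formation.
3. **Step 5 (MOM removal).** The Lewis acid may cyclize a prenyl group onto the adjacent phenol to a chroman, or the thiol may add to the prenyl alkenes.
   - *Fallback (different approach):* replace the MOM groups with allyl ethers from the start (allyl bromide/K2CO3 in place of MOMCl) and remove them at the end with Pd(PPh3)4/K2CO3 in MeOH, which is neutral toward the prenyl groups.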